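The closed, stirred flask you asked about starts with free monomer, initiator and transfer agent, and your hunch was that the transfer agent would stall it.

free monomer 0.50 mM; transfer agent 0.0150 mM; initiator 25 µM; time 2.5 min

    free monomer + initiator → living end + monomer in chains (k1 = 8200 L mol⁻¹ s⁻¹)
    free monomer + living end → monomer in chains + living end, rate k2*[living end]*[free monomer] (k2 = 20000 L mol⁻¹ s⁻¹)
    living end + transfer agent → dead chain (k3 = 44000 L mol⁻¹ s⁻¹)
    monomer in chains ⇌ isomer of the product (K4 = 8.4, k4 = 0.63 s⁻¹)

- the reaction counts as stopped when no species that holds the free monomer changes by six tenths of a point or more over the second half of the time
- run time (flask): 2.5 min

- the state of affairs at 2.5 min: stopped, and by what, or still going (no working catalyst is left / it is still moving / forward and back rates have come level / all of the free monomer has reacted)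
- part of the free monomer gone at 2.5 min
- the monomer in chains standing at 2.5 min, as a percentage of the free monomer charged

I reckoned this flask by what is left, not by what is made. At the charge of free monomer, the initiator had a half-life of

0.169 s,

which is short against 2.5 min, so I counted its whole charge as living ends. Each transfer agent removes one living end, and there was more initiator than transfer agent, so I expected a surplus of ends to survive:

surviving living ends = 0.0100 mM

These surviving ends gave a late pace for free monomer of 0.200 s⁻¹; earlier, while more ends stood, I expected a higher pace. As a rough estimate I ran the fraction left down exponentially at that late pace over the whole time:

conversion = one minus e to the minus (0.200 s⁻¹ × 150 s) = >99.9%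

I therefore took the free monomer to be used up. The exchange between monomer in chains and isomer of the product has a relaxation half-life of 0.983 s, short against 2.5 min, which puts the split under thermodynamic control:

1 / (1 + 8.4) = 10.6%

I called this the chain share: the fraction of reacted monomer left as monomer in chains once the exchange has balanced. Multiplying it by the conversion gave

monomer in chains = 10.6%

The forecast gave all of the free monomer has reacted, conversion 100% and monomer in chains 10.6%, from 10.4% to 10.9%, noting that the exchange “relaxes in under two seconds”. The simulation gave all of the free monomer has reacted, conversion 100% and monomer in chains 10.6%.

The exchange is what cut this flask down to the chain share: with that step taken away, monomer in chains stood at 100% instead of 10.6%. Your hunch fits the neighbour charged with 0.0062 mM of initiator, less than its transfer agent: at 2.50 min it held 0 mM of living end and 77.5% of free monomer. The chain share of the 22.5% that reacted there is 2.38%, and that flask held 2.39% of monomer in chains.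

The constants were chosen freely, and the outcome is calculated.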